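**Strategy.** Core numbering of the bicyclo[2.2.2]octane: C1 methyl bridgehead, C2 ketone, C3 carbinol, C4 CH bridgehead, C5 CH2, C6 spiro carbon, C7 ketone, C8 enol carbon. Everything rests on the C1–C6 bond. C6 is a ketal-level carbon (ether O, lactone C=O), so it is first parked on the C3 oxygen. A Giese reaction joins a shikimate-derived iodoketal to sorbicillinol acetate at C4, and acid closes the five-membered spiroketal ring O–C3–C4–C5–C6. In the key step this ring is ionised and the silylated 2-methyl-1,3-dione carbon C1 captures C6. The five-membered ring grows into the carbocycle C1–C6, the bicycle closes, and both quaternary stereocentres C1 and C6 are set.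

Key step: step 10

Assumption: 2,4-dimethylresorcinol and methyl 2-methoxyacrylate are taken as catalogue chemicals; enolised tricarbonyl units are drawn as one tautomer; the ketal carbon of 10–14 is an epimer mixture that converges in step 9 and is left undefined in the SMILES.

Step 1
Reactants: 1 2,4-dimethylresorcinol; 2 sorbic acid
Product: 3 sorbicillin = (2E,4E)-1-(2,4-dihydroxy-3,5-dimethylphenyl)hexa-2,4-dien-1-one
Conditions: BF3·OEt2 (neat), 100 °C
Reagents that add atoms: none
Why: Friedel–Crafts (Nencki-type) acylation: BF3 activates the acid and attack occurs at the only unsubstituted ring carbon that is ortho to one hydroxyl and para to the other, so the aryl ketone should form with the E,E-diene intact and without any stereocentre.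

Step 2
Reactants: 3 sorbicillin
Product: 4 (±)-sorbicillinol acetate = racemic 5-[(2E,4E)-hexa-2,4-dienoyl]-4-hydroxy-1,3-dimethyl-2-oxocyclohexa-3,5-dien-1-yl acetate
Conditions: Pb(OAc)4, AcOH/CH2Cl2, 23 °C
Reagents that add atoms: lead tetraacetate, CC(=O)O[Pb](OC(C)=O)(OC(C)=O)OC(C)=O
Why: Wessely oxidation: the non-chelated phenol binds tetravalent lead and an acetate ligand is delivered to the methyl-bearing ortho carbon remote from the second oxygen, which should give the linearly conjugated 6-acetoxy-2,4-dienone; the new quaternary carbon (later C3) forms as a racemate and its R antipode is selected in step 7.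

Step 3
Reactants: 5 (−)-shikimic acid
Product: 6 methyl shikimate 4,5-butane-2,3-diacetal (BDA; 3-OH free; both ketal carbons S with axial OMe)
Conditions: butane-2,3-dione, HC(OMe)3, camphorsulfonic acid (cat.), MeOH, reflux
Reagents that add atoms: butane-2,3-dione, CC(=O)C(C)=O; methanol, CO
Why: Fischer esterification and BDA formation in one flask: the bis-ketal forms only on the trans-diequatorial C4/C5 diol with both methoxy groups axial (anomeric effect), which fixes the two new ketal centres and leaves the allylic C3 hydroxyl free.

Step 4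
Reactants: 6 BDA-protected methyl shikimate
Product: 7 3-epi 4-nitrobenzoate (C3 inverted; ester oxygen trans to O4)
Conditions: 4-nitrobenzoic acid, PPh3, DIAD, THF, 0 to 23 °C
Reagents that add atoms: 4-nitrobenzoic acid, OC(=O)c1ccc(cc1)[N+](=O)[O-]
Why: Mitsunobu reaction: the allylic C3 alcohol is activated as its oxyphosphonium salt and displaced by the carboxylate with SN2 inversion, which sets the 3S configuration (trans to the C4 oxygen) that the target requires.

Step 5
Reactants: 7 3-epi 4-nitrobenzoate
Product: 8 BDA-protected methyl 3-epi-shikimate (free 3S alcohol)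
Conditions: K2CO3 (cat.), MeOH, 0 °C
Reagents that add atoms: none
Why: Zemplén-type transesterification: methoxide cleaves the electron-poor aryl ester much faster than it touches the conjugated methyl ester, which in methanol can only exchange with itself, and no stereocentre is affected.

Step 6
Reactants: 8 BDA-protected methyl 3-epi-shikimate; 9 methyl 2-methoxyacrylate
Product: 10 mixed iodoketal (O3 of 8 bound to C2 of methyl 3-iodo-2-methoxypropanoate)
Conditions: N-iodosuccinimide, 4 Å molecular sieves, CH2Cl2/MeCN, −20 to 23 °C
Reagents that add atoms: N-iodosuccinimide, O=C1CCC(=O)N1I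
Why: Iodoacetalisation (haloetherification, first half of the Ueno–Stork protocol): iodonium attack on the CH2 terminus of the captodative enol ether gives an oxocarbenium ion that the only free hydroxyl traps, which fixes the ether at O3; the new ketal carbon (later C6) forms as both epimers, which is harmless because it is planarised again in steps 9 and 10.

Step 7
Reactants: 10 mixed iodoketal; 4 (±)-sorbicillinol acetate (3 equiv)
Product: 11 Giese adduct (C3 R with OAc; C4 R with its CH2 arm cis to the C3 oxygen; ring as enolised 4-sorboyl-2-methylcyclohexane-1,3-dione)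
Conditions: (TMS)3SiH and 2,2'-azobis(4-methoxy-2,4-dimethylvaleronitrile) added slowly, PhCF3, 40 °C; chromatographic separation of the diastereomers
Reagents that add atoms: none
Why: Giese reaction: the primary radical from iodine abstraction is nucleophilic and adds to C4, the unsubstituted terminus of the doubly acceptor-activated ring alkene, anti to the C3 methyl group (syn to the smaller acetoxy group), which sets C4 cis to the C3 oxygen, and the stabilised tricarbonyl radical takes hydrogen from the silane; the adduct of the S antipode of 4 is a diastereomer and is removed by chromatography.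

Step 8
Reactants: 11 Giese adduct
Product: 12 tertiary carbinol (free C3–OH)
Conditions: K2CO3 (3 equiv), MeOH, 0 °C; aqueous NaH2PO4 work-up
Reagents that add atoms: none
Why: Base-mediated methanolysis: the adjacent carbonyl system activates the tertiary acetate for cleavage while the substrate is protected as its enolate, the methyl esters can only exchange with methanol and the ketals are inert to base, so no stereocentre is affected.

Step 9
Reactants: 12 tertiary carbinol
Product: 15 spiroketal (C3 oxygen bound to C6; five-membered ring O-C3-C4-C5-C6 spiro to the trans-fused dioxanone; C3 oxygen axial), via diol 13 (not isolated), via methoxy lactone 14 (not isolated)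
Conditions: TFA/H2O/CH2Cl2, 0 to 23 °C; evaporate; then TfOH (5 mol %), 4 Å molecular sieves, CH2Cl2, −20 °C
Reagents that add atoms: none
Why: Aqueous acid hydrolyses the BDA bis-ketal but not the ester-deactivated pyruvate-type ketal, the freed C4' hydroxyl lactonises to the six-membered dioxanone, and anhydrous acid then exchanges the methoxy group for the neighbouring tertiary C3 hydroxyl (transketalisation; 5-exo capture of the oxocarbenium ion by oxygen is faster than attack by carbon), the spiro centre settling under anomeric control with the C3 oxygen axial.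

Step 10
Reactants: 15 spiroketal
Product: 19 target CNP0259039.2, via tris-TMS spiroketal 16 (not isolated), via oxocarbenium triflate 17 (not isolated), via tris-TMS adduct 18 (not isolated)
Conditions: N,O-bis(trimethylsilyl)acetamide (4 equiv), CH2Cl2, 23 °C; then TMSOTf (0.3 equiv), −40 to 0 °C; then HF·pyridine, THF, 0 °C
Reagents that add atoms: none
Why: Neutral silylation turns both enols and the secondary alcohol into TMS ethers (16), TMSOTf then silylates the ketal oxygen on C3 so that the C6–O bond of the ring O–C3–C4–C5–C6 ionises to the dioxanone oxocarbenium ion 17, and the silyl enol ether carbon C1 attacks C6 and releases its TMS group, so the oxygen leaves the ring, C2 and C1 enter it, the five-membered ketal ring becomes the six-membered carbocycle C1–C6, and the bicyclo[2.2.2]octane closes. The closest known reaction type is the Mukaiyama-type alkylation of silyl enol ethers with ketals under TMSOTf, including the ring-opening alkylation of cyclic ketals. The new ring closes in a 6-(enolendo)-exo-trig mode, which is allowed for enol nucleophiles. C1 is controlled by the tether, because the C5–C6 arm sits on the ring face fixed by C3 and C4 and reaches only that face of the planar dione; C6 is controlled by stereoelectronically preferred axial attack on the half-chair oxocarbenium ion of the rigid trans-fused dioxanone, which places C1 axial, the lactone carbonyl over the C7–C8 bridge and the ether oxygen next to the C3 oxygen. The step needs C- over O-alkylation and C1 over C8: return to any oxygen, or proton loss from C5, is reversible in this base-free medium whereas the C–C bond is not, and attack by C8 would give a strained cyclobutane. HF·pyridine finally removes the three TMS groups without touching the lactone or the esters.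

**Compound list**

1 | 2,4-dimethylresorcinol | Cc1ccc(O)c(C)c1O | starting material
2 | sorbic acid | C/C=C/C=C/C(=O)O | starting material
3 | sorbicillin | C/C=C/C=C/C(=O)c1cc(C)c(O)c(C)c1O | intermediate
4 | (±)-sorbicillinol acetate (racemic) | CC1=C(O)C(C(=O)/C=C/C=C/C)=CC(C)(OC(C)=O)C1=O | intermediate
5 | (−)-shikimic acid | OC(=O)C1=C[C@@H](O)[C@@H](O)[C@H](O)C1 | starting material
6 | methyl shikimate 4,5-butane-2,3-diacetal | COC(=O)C1=C[C@@H](O)[C@H]2O[C@](C)(OC)[C@@](C)(OC)O[C@@H]2C1 | intermediate
7 | 3-epi 4-nitrobenzoate of 6 | COC(=O)C1=C[C@H](OC(=O)c3ccc(cc3)[N+](=O)[O-])[C@H]2O[C@](C)(OC)[C@@](C)(OC)O[C@@H]2C1 | intermediate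
8 | BDA-protected methyl 3-epi-shikimate | COC(=O)C1=C[C@H](O)[C@H]2O[C@](C)(OC)[C@@](C)(OC)O[C@@H]2C1 | intermediate
9 | methyl 2-methoxyacrylate | C=C(OC)C(=O)OC | starting material
10 | mixed iodoketal (ketal carbon: both epimers) | COC(=O)C1=C[C@H](OC(CI)(OC)C(=O)OC)[C@H]2O[C@](C)(OC)[C@@](C)(OC)O[C@@H]2C1 | intermediate
11 | Giese adduct, C3 acetate | C/C=C/C=C/C(O)=C1/C(=O)C(C)=C(O)[C@](C)(OC(C)=O)[C@@H]1CC(OC)(C(=O)OC)O[C@H]2C=C(C(=O)OC)C[C@H]3O[C@](C)(OC)[C@@](C)(OC)O[C@H]23 | intermediate
12 | tertiary carbinol | C/C=C/C=C/C(O)=C1/C(=O)C(C)=C(O)[C@](C)(O)[C@@H]1CC(OC)(C(=O)OC)O[C@H]2C=C(C(=O)OC)C[C@H]3O[C@](C)(OC)[C@@](C)(OC)O[C@H]23 | intermediate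
13 | diol (BDA removed) | C/C=C/C=C/C(O)=C1/C(=O)C(C)=C(O)[C@](C)(O)[C@@H]1CC(OC)(C(=O)OC)O[C@H]2C=C(C(=O)OC)C[C@@H](O)[C@@H]2O | intermediate
14 | methoxy lactone (3-methoxy-1,4-dioxan-2-one) | C/C=C/C=C/C(O)=C1/C(=O)C(C)=C(O)[C@](C)(O)[C@@H]1CC2(OC)O[C@H]3C=C(C(=O)OC)C[C@@H](O)[C@@H]3OC2=O | intermediate
15 | spiroketal (five-membered ring O–C3–C4–C5–C6) | C/C=C/C=C/C(O)=C1/C(=O)C(C)=C(O)[C@]2(C)O[C@]3(C[C@H]12)O[C@H]4C=C(C(=O)OC)C[C@@H](O)[C@@H]4OC3=O | intermediate
16 | tris-TMS spiroketal | C/C=C/C=C/C(O[Si](C)(C)C)=C1/C(=O)C(C)=C(O[Si](C)(C)C)[C@]2(C)O[C@]3(C[C@H]12)O[C@H]4C=C(C(=O)OC)C[C@@H](O[Si](C)(C)C)[C@@H]4OC3=O | intermediate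
17 | oxocarbenium triflate | C/C=C/C=C/C(O[Si](C)(C)C)=C1/C(=O)C(C)=C(O[Si](C)(C)C)[C@](C)(O[Si](C)(C)C)[C@@H]1CC2=[O+][C@H]3C=C(C(=O)OC)C[C@@H](O[Si](C)(C)C)[C@@H]3OC2=O.[O-]S(=O)(=O)C(F)(F)F | intermediate
18 | tris-TMS adduct (silylated target) | C/C=C/C=C/C(O[Si](C)(C)C)=C1/C(=O)[C@@]2(C)C(=O)[C@](C)(O[Si](C)(C)C)[C@@H]1C[C@]21O[C@H]2C=C(C(=O)OC)C[C@@H](O[Si](C)(C)C)[C@@H]2OC1=O | intermediate
19 | CNP0259039.2 (core C1 S, C3 R, C4 R, C6 S; cyclohexene 3S,4S,5R) | C/C=C/C=C/C(O)=C1/C(=O)[C@@]2(C)C(=O)[C@](C)(O)[C@@H]1C[C@]21O[C@H]2C=C(C(=O)OC)C[C@@H](O)[C@@H]2OC1=O | target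

Total step count: 10. Longest linear sequence: 8 (steps 3–10, from shikimic acid).

**Steps most likely to fail**

1. Step 10. The lactone carbonyl deactivates the ketal, so ionisation may be too slow. The cation may also only shuttle between oxygen nucleophiles and the C5-deprotonated enol ether instead of bonding to the hindered C1.
 - The fallback runs the same ring enlargement in two separate operations, with a halide leaving group and an anionic nucleophile.
 - It sets out from 15, which is silylated with N,O-bis(trimethylsilyl)acetamide alone, and 16 is isolated.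
 - TMSBr cleaves the spiroketal to the ring-opened tetra-TMS C6 bromide F1.
 - Anhydrous fluoride (tetrabutylammonium difluorotriphenylsilicate, THF, −40 °C) unmasks the dione enolate, which displaces the tertiary bromide at carbon.
 - The sequence returns to the route at 18, which HF·pyridine converts into 19.

2. Step 7. The radical may add to the sorbyl chain, may be reduced before it adds, or may add to C4 with poor facial selectivity.
 - The fallback sets out from 10 and uses an acceptor without the dienyl chain.
 - Commercial clavatol (2,4-dihydroxy-3,5-dimethylacetophenone) is oxidised with Pb(OAc)4 to the racemic acetyl acetoxydienone F2.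
 - The same silane-mediated addition of 10 gives the acetyl analogue of the adduct F3.
 - A boron-templated aldol condensation of its acetyl methyl group with (E)-but-2-enal (B2O3, B(OBu)3, BuNH2, EtOAc) then builds the sorbyl chain.
 - The sequence returns to the route at 11.

3. Step 9. The acyclic mixed ketal may be cleaved during the aqueous acid treatment, which would separate the two halves of an advanced intermediate.
 - The fallback sets out from 10 and closes the dioxanone before the union.
 - Aqueous TFA followed by acid-catalysed lactonisation on this small fragment gives the iodomethyl methoxy dioxanone F4, whose ketal is now cyclic and robust.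
 - The Giese reaction with (±)-4 gives the lactone acetate F5.
 - K2CO3 in MeOH removes the acetate and opens the lactone to the methyl ester.
 - The sequence returns to the route at 13, which is closed to 15 under the anhydrous TfOH conditions only.

**Further compounds**

F1 | step 10 | ring-opened tetra-TMS C6 bromide | C/C=C/C=C/C(O[Si](C)(C)C)=C1/C(=O)C(C)=C(O[Si](C)(C)C)[C@](C)(O[Si](C)(C)C)[C@@H]1CC2(Br)O[C@H]3C=C(C(=O)OC)C[C@@H](O[Si](C)(C)C)[C@@H]3OC2=O
F2 | step 7 | racemic 5-acetyl-4-hydroxy-1,3-dimethyl-2-oxocyclohexa-3,5-dien-1-yl acetate | CC1=C(O)C(C(C)=O)=CC(C)(OC(C)=O)C1=O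
F3 | step 7 | acetyl analogue of adduct 11 | C/C(O)=C1/C(=O)C(C)=C(O)[C@](C)(OC(C)=O)[C@@H]1CC(OC)(C(=O)OC)O[C@H]2C=C(C(=O)OC)C[C@H]3O[C@](C)(OC)[C@@](C)(OC)O[C@H]23
F4 | step 9 | iodomethyl methoxy dioxanone | COC1(CI)O[C@H]2C=C(C(=O)OC)C[C@@H](O)[C@@H]2OC1=O
F5 | step 9 | lactone acetate | C/C=C/C=C/C(O)=C1/C(=O)C(C)=C(O)[C@](C)(OC(C)=O)[C@@H]1CC2(OC)O[C@H]3C=C(C(=O)OC)C[C@@H](O)[C@@H]3OC2=O
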